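Assumption (remark on the chemistry): locants and CIP descriptors of all intermediates use germacrane numbering, so a descriptor can change between neighbouring compounds when substituent priorities change although no bond at that centre is touched; cycloadduct 23 is drawn as its 3S epimer, and either epimer or their mixture is carried on.

Abbreviations: TES = triethylsilyl, TBS = tert-butyldimethylsilyl, PMB = 4-methoxybenzyl.

## The problem

Lychnopholide (35) is a furanoheliangolide. Its ten-membered carbocycle is numbered as a germacrane: C1 ketone, C2=C3 furanone alkene, Z-C4=C5 with methyl C15 on C4, C6 lactone carbinol, C7, C8 angelate carbinol, C9 methylene, quaternary C10 with methyl C14, C11=C13 methylene, C12 lactone carbonyl. The carbocycle is bridged twice: by a 3(2H)-furanone whose ring oxygen joins C10 to C3, and by a trans-fused α-methylene-γ-lactone across C6 and C7. A synthesis therefore has to close a strained medium ring that contains a Z-trisubstituted alkene and the sp2 carbons of the furanone, with no template to help. Of the four stereocentres, C6, C7 and C8 are contiguous and can be related to one another: C6 can direct an addition at C7 of a butenolide, and C7 biases a reduction at C8, though in the unwanted sense. The quaternary C10 is insulated by the C9 methylene and is best taken from the chiral pool. The methylene lactone is a Michael acceptor and a dipolarophile, the angelate isomerises to the tiglate and survives neither enolate nor hydride chemistry, and the furanone dienone is base-sensitive through its vinylogous C6 hydrogen. The enabling feature is the C1–C2–C3 segment of the furanone, a 1,3-dioxygenated three-carbon unit next to the oxygen-bearing C10. It is the retron of a 2-isoxazoline made from a nitrile oxide at C1 and a terminal C2=C3 alkene, so one event can close the carbocycle and lay down the furanone oxidation pattern.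

## Retrosynthesis

**Angelate (C8–O acyl bond).** 35 is cut to alcohol 32 and angelic acid 33. The ester is attached last because it would not survive the amide base of the methylenation, the borane reduction or the nitrile oxide stage. The forward step must acylate a hindered secondary alcohol without Z-to-E isomerisation and without addition to the methylene lactone.

**Methylene (C11=C13).** 32 goes back through silyl ether 31 to the 13-nor lactone 28. The lactone is carried saturated because a C11=C13 alkene would intercept the dipole in a seven-membered closure and would take up the ammonia set free when the isoxazoline is cleaved. The forward step asks for kinetic enolisation of the lactone next to the furanone. This is reasonable because the furanone has no α′ or γ hydrogen (C10 is quaternary, C4 is sp2).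

**Furanone (O–C3 bond).** 28 is opened to the 1,3-diketone 26, with the C10 oxygen as a TES ether and the C8 oxygen as a TBS ether. Acid removes the more labile TES group; the tertiary hydroxyl adds to the C3 carbonyl and water is lost. Keeping C8 silylated excludes the alternative addition of a C8 hydroxyl to the C1 carbonyl.

**Diketone to isoxazoline.** 26 comes from β-hydroxy ketone 25 by oxidation, and 25 from isoxazoline 23 by N–O cleavage and imine hydrolysis. The isoxazoline is a masked aldol that stores C1 as C=N and C3 as C–O.

**Key cut (C1–C2 and O–C3).** 23 is opened to nitrile oxide 22, generated from aldoxime 20. Cuts elsewhere in the ring (C5–C6, C3–C4) would need the furanone made beforehand on an open chain. This cut removes two rings and the C1/C3 oxygen pattern at once and leaves a lactone carrying two side chains. The forward reaction must deliver the dipole carbon to the terminal CH2, outrun dimerisation, and leave the trisubstituted C4=C5 alone.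

**Oxime (C1).** 20 comes from aldehyde 19, 19 from alcohol 18, and 18 from PMB ether 17. C1 stays a PMB ether until the end because an oxime would not survive the olefination and coupling steps. PMB is orthogonal to every silyl ether in the molecule.

**Z-diene (C3–C4 and C4=C5).** 17 is cut at C3–C4 to vinyl iodide 15 and vinylboronate 16. 15 is cut at C4=C5 to aldehyde 14, which comes from the primary TES ether 13. The diene is built after the C7–C8 bond. Attaching it earlier would place a doubly allylic, vinylogously acidic hydrogen at C6 of a butenolide, and a basic carbanion would racemise or isomerise it. It would also force an alkyne semihydrogenation in the presence of a diene. The forward steps need Z-selective olefination and a coupling with retention.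

**C8 carbinol.** 13 comes from alcohol 12, 12 from ketone 11, and 11 from dithiane 10. A Felkin–Anh analysis of 11 (C6 as the large group on C7) predicts the 8R alcohol, so the 8S centre is set by reagent control.

**C7–C8 bond.** 10 is cut to lithiated dithiane 9 (from 6) and butenolide 8. An acyl anion adds to the butenolide anti to the C6 substituent, so C6 sets C7. The cut divides the molecule into two fragments of similar size, each with one chiral-pool stereocentre.

**Fragments.** 6 comes from alcohol 5, made by opening epoxide 2 with 2-lithio-1,3-dithiane 4 (from 3); this forms C8–C9 and brings in C10 intact. 2 is the PMB ether of (S)-2-methylglycidol 1. 8 is the TES ether of the commercial butenolide 7.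

## Roads not taken

**Alternative 1:** biomimetic ether closure. The cut is the C10–O bond of the furanone together with the C1 oxygen, leading back to the 3-oxo heliangolide A1, which has an E-C1=C10 alkene. Forward, dimethyldioxirane epoxidises C1=C10. Catalytic pyridinium p-toluenesulfonate then lets the C3 carbonyl oxygen open the epoxide at the tertiary C10, and loss of a C2 proton gives the 1-hydroxy enol ether A2. Oxidation at C1 finishes the target.
- Merits: the endgame is very short, no base or enolate is needed so the angelate and methylene lactone can already be present, and C10 is set by the alkene geometry and epoxide face and not by a purchased stereocentre.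
- Weak points: A1 is a ten-membered E,Z-dienone lactone with three stereocentres and is as hard to close as the target. The epoxidation face, and hence C10, depends on the macrocycle conformation. Transannular attack by the C4=C5 alkene competes.
- Comparison: in endgame economy this road is better. The chosen plan offers a ring closure that also installs the oxygen pattern, and a C10 centre fixed from the first step.

**Alternative 2:** Nozaki–Hiyama–Kishi closure at C5–C6. The cut leads to the seco Z-iodoalkene aldehyde A3, which already carries furanone, angelate and the C11 methylene with C12 as a silyl ether. Forward, CrCl2 with catalytic NiCl2 turns the alkenyl iodide into an alkenylchromium that adds to the C6 aldehyde and gives allylic alcohol A4. Desilylation and oxidative lactonisation follow.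
- Merits: this is probably the most dependable way to close such a ring. It tolerates ester, furanone and the 1,1-disubstituted alkene, and little remains after cyclisation.
- Weak points: C6 is created in the ring closure and its configuration depends on the macrocyclic transition state. The aldehyde in A3 carries a β-acyloxy group and can eliminate. The divalent chromium salt is needed in excess. The furanone of A3 must be built separately.
- Comparison: for the C–C bond-forming event itself this road is at least as good. The chosen plan fixes C6 from the chiral pool, derives C7 from it, and obtains the furanone from the ring closure without extra chemistry.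

**Alternative 3:** Heck macrocyclisation at C3–C4. The cut leads to A5, a 3-unsubstituted furanone tethered to a Z-vinyl iodide at C4. Forward, zerovalent palladium (from Pd(OAc)2, P(o-tolyl)3 and Ag2CO3) inserts into the C–I bond, the alkenylpalladium adds across C2=C3, and β-hydride elimination restores the furanone in A6. A6 is the same compound as 28 of the chosen route.
- Merits: it is catalytic, creates no throw-away stereocentre, and reaches 28 without the three redox and acid steps that follow the cycloaddition.
- Weak points: syn carbopalladation of the cyclic enone places palladium on C2 anti to the C3 hydrogen. Elimination must therefore wait for epimerisation through a palladium enolate. C3 is also the oxygen-substituted, less electrophilic alkene carbon, and the ring is strained.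
- Comparison: this road is shorter on paper. The chosen plan relies on a concerted ring closure with no such stereoelectronic demand and with an intrinsic regiochemical preference for the needed bond.

Key step: step 15

## Route

Step 1
Reactants: 1 (S)-2-methylglycidol
Product: 2 (R)-2-[(4-methoxybenzyloxy)methyl]-2-methyloxirane
Conditions: NaH, 4-methoxybenzyl chloride, Bu4NI (cat.), THF, 0 °C to rt
Reagents that add atoms: 4-methoxybenzyl chloride, COc1ccc(CCl)cc1
Why: Williamson ether synthesis on the primary alkoxide; the Payne rearrangement open to this alkoxide is degenerate for a 2-methylglycidol and returns the same enantiomer, so the future C10 is untouched (the descriptor changes from S to R only because the ether raises the priority of the CH2O arm).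

Step 2
Reactants: 2 (R)-2-[(4-methoxybenzyloxy)methyl]-2-methyloxirane; 3 1,3-dithiane
Product: 5 (R)-1-(1,3-dithian-2-yl)-3-(4-methoxybenzyloxy)-2-methylpropan-2-ol, via 2-lithio-1,3-dithiane 4 (not isolated)
Conditions: 3, n-BuLi, THF, −30 °C; then 2, −30 °C to rt; H2O
Reagents that add atoms: none
Why: Corey–Seebach alkylation; the lithiated dithiane opens the 2,2-disubstituted epoxide by SN2 attack at its unsubstituted CH2 (future C9), forming C8–C9 and releasing the tertiary C10 alkoxide without touching the stereocentre.

Step 3
Reactants: 5 (R)-1-(1,3-dithian-2-yl)-3-(4-methoxybenzyloxy)-2-methylpropan-2-ol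
Product: 6 (R)-2-[3-(4-methoxybenzyloxy)-2-methyl-2-(triethylsilyloxy)propyl]-1,3-dithiane
Conditions: TESOTf, 2,6-lutidine, CH2Cl2, −78 to 0 °C
Reagents that add atoms: triethylsilyl trifluoromethanesulfonate, CC[Si](CC)(CC)OS(=O)(=O)C(F)(F)F
Why: Silyl triflate with a hindered pyridine base silylates tertiary alcohols; the TES ether shields the C10 oxygen from the organolithium and nitrile oxide steps and is the most acid-labile silyl group later on, as step 18 requires.

Step 4
Reactants: 7 (S)-5-(hydroxymethyl)furan-2(5H)-one
Product: 8 (S)-5-(triethylsilyloxymethyl)furan-2(5H)-one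
Conditions: TESCl, imidazole, CH2Cl2, 0 °C
Reagents that add atoms: chlorotriethylsilane, CC[Si](Cl)(CC)CC
Why: Standard silylation with imidazole, mild enough for the base-sensitive butenolide; a primary TES ether is chosen because step 9 can oxidise it directly to the aldehyde.

Step 5
Reactants: 6 (R)-2-[3-(4-methoxybenzyloxy)-2-methyl-2-(triethylsilyloxy)propyl]-1,3-dithiane; 8 (S)-5-(triethylsilyloxymethyl)furan-2(5H)-one
Product: 10 (6S,7S,10R)-C8-dithianyl trans-lactone [C5–OTES; C10–OTES; C1–OPMB], via 2-lithio derivative of dithiane 9 (not isolated)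
Conditions: 6, t-BuLi, THF/HMPA (9:1), −78 °C; then 8, −78 °C; AcOH
Reagents that add atoms: none
Why: Michael addition of an acyl anion equivalent (dithiane umpolung); HMPA gives a solvent-separated, soft carbanion that adds 1,4 to the butenolide from the face anti to the C6 substituent, which sets C7 trans to C6, and the stabilised carbanion does not accept the TES group from the C10 oxygen.

Step 6
Reactants: 10 (6S,7S,10R)-C8-dithianyl trans-lactone [C5–OTES; C10–OTES; C1–OPMB]
Product: 11 (6S,7S,10R)-C8 ketone [C5–OTES; C10–OTES; C1–OPMB]
Conditions: MeI, CaCO3, MeCN/H2O (9:1), 45 °C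
Reagents that add atoms: water, O
Why: Alkylative dithiane hydrolysis; S-methylation turns sulfur into a leaving group and water delivers the carbonyl oxygen, while CaCO3 keeps the medium neutral so that the primary TES ether, the PMB ether and the β-acyloxy ketone (prone to E1cB opening under base) survive.

Step 7
Reactants: 11 (6S,7S,10R)-C8 ketone [C5–OTES; C10–OTES; C1–OPMB]
Product: 12 (6S,7R,8S,10R)-C8 alcohol [C5–OTES; C10–OTES; C1–OPMB]
Conditions: (R)-2-methyl-CBS-oxazaborolidine, BH3·SMe2, THF, −30 °C; MeOH
Reagents that add atoms: none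
Why: Corey–Bakshi–Shibata (Corey–Itsuno) reduction; the (R)-catalyst should deliver hydride to the Re face of a ketone whose large flank is the α-branched ring carbon C7 and whose small flank is C9H2, giving 8S, and catalyst control is chosen because the Felkin–Anh preference of C7 points to 8R; borane at −30 °C leaves the lactone.

Step 8
Reactants: 12 (6S,7R,8S,10R)-C8 alcohol [C5–OTES; C10–OTES; C1–OPMB]
Product: 13 (6S,7S,8S,10R)-C8 TBS ether [C5–OTES; C10–OTES; C1–OPMB]
Conditions: TBSOTf, 2,6-lutidine, CH2Cl2, −78 to 0 °C
Reagents that add atoms: tert-butyldimethylsilyl trifluoromethanesulfonate, CC(C)(C)[Si](C)(C)OS(=O)(=O)C(F)(F)F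
Why: Silyl triflate protection of a hindered secondary alcohol, done before the C8 hydroxyl can translactonise onto C12; TBS outlasts the C10 TES ether in acid and is removed by fluoride at the end.

Step 9
Reactants: 13 (6S,7S,8S,10R)-C8 TBS ether [C5–OTES; C10–OTES; C1–OPMB]
Product: 14 (6S,7S,8S,10R)-C5 aldehyde [C8–OTBS; C10–OTES; C1–OPMB]
Conditions: (COCl)2, DMSO, CH2Cl2, −78 to −40 °C; then Et3N, −78 to 0 °C
Reagents that add atoms: none
Why: Swern oxidation with in-situ desilylation; the chlorosulfonium reagent cleaves primary TES ethers and oxidises the freed alcohol to the aldehyde, while tertiary TES, secondary TBS and PMB ethers are inert; the aldehyde is used crude to protect C6.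

Step 10
Reactants: 14 (6S,7S,8S,10R)-C5 aldehyde [C8–OTBS; C10–OTES; C1–OPMB]
Product: 15 (4Z,6S,7S,8S,10R)-C4 vinyl iodide [C8–OTBS; C10–OTES; C1–OPMB]
Conditions: [Ph3PEt]I, n-BuLi, THF, rt; I2, −78 °C; NaN(SiMe3)2, −20 °C; then 14, −78 to −20 °C
Reagents that add atoms: ethyltriphenylphosphonium iodide, CC[P+](c1ccccc1)(c1ccccc1)c1ccccc1.[I-]; iodine, II
Why: Stork–Zhao-type Wittig iodo-olefination; the α-iodo ylide reacts with aldehydes under kinetic control to give (Z)-2-iodoalk-2-enes, placing iodine cis to C6 and the methyl C15 trans, and the low temperature and non-enolising ylide spare C6 and the lactone.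

Step 11
Reactants: 15 (4Z,6S,7S,8S,10R)-C4 vinyl iodide [C8–OTBS; C10–OTES; C1–OPMB]; 16 vinylboronic acid pinacol ester
Product: 17 (4Z,6R,7S,8S,10R)-diene PMB ether [C8–OTBS; C10–OTES]
Conditions: 16, PdCl2(dppf) (5 mol %), K3PO4 (aq), THF, 40 °C
Reagents that add atoms: none
Why: Suzuki–Miyaura coupling; oxidative addition, transmetalation and reductive elimination all keep the alkene geometry, so the vinyl group (C2=C3) replaces iodine cis to C6 and the Z-diene results, and mild phosphate base tolerates the lactone and silyl ethers.

Step 12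
Reactants: 17 (4Z,6R,7S,8S,10R)-diene PMB ether [C8–OTBS; C10–OTES]
Product: 18 (4Z,6R,7S,8S,10R)-diene C1 alcohol [C8–OTBS; C10–OTES]
Conditions: DDQ, CH2Cl2/pH 7 buffer, 0 °C
Reagents that add atoms: none
Why: Oxidative PMB ether cleavage at the electron-rich benzylic position; the buffer prevents a silyl shift to the new primary hydroxyl, and the diene is spared because its Z-substituent blocks the s-cis conformer a Diels–Alder reaction with DDQ would need.

Step 13
Reactants: 18 (4Z,6R,7S,8S,10R)-diene C1 alcohol [C8–OTBS; C10–OTES]
Product: 19 (4Z,6R,7S,8S,10R)-diene C1 aldehyde [C8–OTBS; C10–OTES]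
Conditions: Dess–Martin periodinane, NaHCO3, CH2Cl2, 0 °C to rt
Reagents that add atoms: none
Why: Dess–Martin oxidation of a neopentyl-type primary alcohol; the aldehyde has no α-hydrogen (C10 is quaternary), so neither epimerisation nor enolisation is possible.

Step 14
Reactants: 19 (4Z,6R,7S,8S,10R)-diene C1 aldehyde [C8–OTBS; C10–OTES]
Product: 20 (4Z,6R,7S,8S,10R)-seco diene (E)-aldoxime [C8–OTBS; C10–OTES]
Conditions: NH2OH·HCl, pyridine, EtOH, rt
Reagents that add atoms: hydroxylamine hydrochloride, NO.Cl
Why: Oxime condensation; the aldehyde reacts far faster than the lactone, and the oxime geometry does not matter because the nitrile oxide derived from it is linear.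

Step 15
Reactants: 20 (4Z,6R,7S,8S,10R)-seco diene (E)-aldoxime [C8–OTBS; C10–OTES]
Product: 23 (3S,6R,7S,8S,10R)-isoxazoline-bridged ten-membered carbocycle [C8–OTBS; C10–OTES], via hydroximoyl chloride 21 (not isolated), via nitrile oxide 22 (not isolated)
Conditions: NaOCl (aq), CH2Cl2, 0 °C to rt; 20 added by syringe pump to about 1 mM
Reagents that add atoms: none
Why: Hypochlorite chlorinates the oxime carbon to hydroximoyl chloride 21, and loss of HCl at the aqueous interface gives nitrile oxide 22, which adds to the terminal C2=C3 alkene in a concerted, asynchronous [3+2] (Huisgen) cycloaddition; the closest known reaction type is the intramolecular nitrile oxide–alkene cycloaddition that closes medium and large carbocycles as bridged 2-isoxazolines. The ten-membered carbocycle closes through the C1–C2 bond in the bridged mode, with both alkene carbons ending inside the new ring, and the isoxazoline closes in the same transition state through O–C3. The only new stereocentre, C3, is set by which face of the vinyl group the tethered dipole reaches, a matter of the conformation imposed by the trans lactone and the Z-alkene; it is not steered, because step 17 turns C3 into a carbonyl and both epimers converge. Regioselectivity (dipole carbon to the CH2 terminus, oxygen to C3) follows the normal polarity for a monosubstituted, diene-conjugated alkene, and the opposite orientation would need a nine-membered ring with the electronically disfavoured alignment. Site selectivity rests on the much higher rate of a monosubstituted alkene over the trisubstituted C4=C5 and on the absence of the C11 methylene at this stage. Dimerisation to furoxans is the competing path; it is held back by high dilution and by the fully substituted, silyloxy-bearing C10 next to the dipole, which hinders approach of a second dipole more than that of the tethered CH2.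

Step 16
Reactants: 23 (3S,6R,7S,8S,10R)-isoxazoline-bridged ten-membered carbocycle [C8–OTBS; C10–OTES]
Product: 25 (3S,6R,7S,8S,10R)-3-hydroxy-1-ketone [C8–OTBS; C10–OTES], via β-hydroxy imine 24 (not isolated)
Conditions: Mo(CO)6, MeCN/H2O (10:1), 80 °C
Reagents that add atoms: water, O
Why: Reductive N–O cleavage of a 2-isoxazoline by zerovalent molybdenum followed by hydrolysis of the β-hydroxy imine; the conditions are neutral and non-hydrogenative, so the Z-alkene, the lactone and both silyl ethers are kept, which hydrogenolysis over Raney Ni would not allow.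

Step 17
Reactants: 25 (3S,6R,7S,8S,10R)-3-hydroxy-1-ketone [C8–OTBS; C10–OTES]
Product: 26 (6R,7S,8S,10R)-1,3-diketone [C8–OTBS; C10–OTES]
Conditions: Dess–Martin periodinane, NaHCO3, CH2Cl2, rt
Reagents that add atoms: none
Why: Dess–Martin oxidation of an allylic β-hydroxy ketone to the 1,3-diketone (resting as its enol); the step removes the C3 stereocentre, so both cycloadduct epimers converge.

Step 18
Reactants: 26 (6R,7S,8S,10R)-1,3-diketone [C8–OTBS; C10–OTES]
Product: 28 (6R,7S,8S,10R)-13-nor furanone lactone 8-O-TBS ether, via 10-hydroxy-1,3-diketone 27 (not isolated)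
Conditions: p-TsOH·H2O (cat.), THF/H2O, rt
Reagents that add atoms: none
Why: Acid solvolysis of the tertiary TES ether (faster than that of the hindered secondary TBS ether), 5-exo-trig addition of the C10 hydroxyl to the C3 carbonyl and dehydration of the hemiketal, the classical cyclodehydration of α′-hydroxy-1,3-diketones to 3(2H)-furanones; with C8 still silylated only the C10 hydroxyl can engage the diketone, and C10 keeps its configuration because its C–O bond is never broken.

Step 19
Reactants: 28 (6R,7S,8S,10R)-13-nor furanone lactone 8-O-TBS ether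
Product: 31 (6R,7S,8S,10R)-8-O-TBS-8-deangeloyl-lychnopholide, via Mannich base 29 (not isolated), via trimethylammonium iodide 30 (not isolated)
Conditions: LiN(SiMe3)2, THF, −78 °C; CH2=NMe2+ I−, −78 to 0 °C; then MeI, THF/MeOH, rt; then NaHCO3 (aq), CH2Cl2, rt
Reagents that add atoms: N,N-dimethylmethyleneiminium iodide, C=[N+](C)C.[I-]
Why: Eschenmoser methylenation; the lactone CH2 (C11) is the only site open to carbonyl-directed kinetic deprotonation (the furanone has no α′ or γ hydrogen, and its vinylogous C6 hydrogen is remote from the carbonyl), the enolate undergoes a Mannich reaction with the iminium salt, and exhaustive methylation followed by E1cB loss of trimethylamine gives the exocyclic C11=C13 alkene.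

Step 20
Reactants: 31 (6R,7S,8S,10R)-8-O-TBS-8-deangeloyl-lychnopholide
Product: 32 (6R,7R,8S,10R)-8-deangeloyl-lychnopholide
Conditions: HF·pyridine, pyridine, THF, 0 °C to rt
Reagents that add atoms: none
Why: Fluoride-mediated desilylation under buffered, weakly acidic conditions that neither add to the methylene lactone (as basic Bu4NF might) nor disturb the furanone.

Step 21
Reactants: 32 (6R,7R,8S,10R)-8-deangeloyl-lychnopholide; 33 angelic acid
Product: 35 lychnopholide, via angelic 2,4,6-trichlorobenzoic anhydride 34 (not isolated)
Conditions: 33, 2,4,6-trichlorobenzoyl chloride, Et3N, toluene, rt; then 32, toluene, 80 °C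
Reagents that add atoms: none
Why: Yamaguchi-type esterification through the mixed anhydride without a nucleophilic catalyst; the alcohol attacks the less hindered angeloyl carbonyl, and leaving out DMAP and strong base avoids both the addition–elimination that turns angelates into tiglates and conjugate addition to the methylene lactone.

## Compound list

1 | (S)-2-methylglycidol [(S)-(2-methyloxiran-2-yl)methanol] | OC[C@@]1(C)CO1 | starting material
2 | (R)-2-[(4-methoxybenzyloxy)methyl]-2-methyloxirane | COc1ccc(COC[C@@]2(C)CO2)cc1 | intermediate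
3 | 1,3-dithiane | C1CSCSC1 | starting material
4 | 2-lithio-1,3-dithiane | [Li]C1SCCCS1 | intermediate (not isolated)
5 | (R)-1-(1,3-dithian-2-yl)-3-(4-methoxybenzyloxy)-2-methylpropan-2-ol | COc1ccc(COC[C@](C)(O)CC2SCCCS2)cc1 | intermediate
6 | (R)-2-[3-(4-methoxybenzyloxy)-2-methyl-2-(triethylsilyloxy)propyl]-1,3-dithiane (C8 dithiane, C9H2, C10(CH3)(OTES), C1H2OPMB) | COc1ccc(COC[C@](C)(O[Si](CC)(CC)CC)CC2SCCCS2)cc1 | intermediate
7 | (S)-5-(hydroxymethyl)furan-2(5H)-one | C1=CC(=O)O[C@@H]1CO | starting material
8 | (S)-5-(triethylsilyloxymethyl)furan-2(5H)-one | C1=CC(=O)O[C@@H]1CO[Si](CC)(CC)CC | intermediate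
9 | 2-lithio derivative of dithiane 6 | COc1ccc(COC[C@](C)(O[Si](CC)(CC)CC)CC2([Li])SCCCS2)cc1 | intermediate (not isolated)
10 | (6S,7S,10R)-C8-dithianyl trans-lactone: γ-lactone (O–C6, C12=O, C11H2, C7) with C5H2OTES on C6 and, trans to it on C7, the dithiane carbon C8 carrying C9H2–C10(CH3)(OTES)–C1H2OPMB | COc1ccc(COC[C@](C)(O[Si](CC)(CC)CC)CC2(SCCCS2)[C@H]3CC(=O)O[C@@H]3CO[Si](CC)(CC)CC)cc1 | intermediate
11 | (6S,7S,10R)-C8 ketone of the same lactone | COc1ccc(COC[C@](C)(O[Si](CC)(CC)CC)CC(=O)[C@H]2CC(=O)O[C@@H]2CO[Si](CC)(CC)CC)cc1 | intermediate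
12 | (6S,7R,8S,10R)-C8 alcohol | COc1ccc(COC[C@](C)(O[Si](CC)(CC)CC)C[C@H](O)[C@H]2CC(=O)O[C@@H]2CO[Si](CC)(CC)CC)cc1 | intermediate
13 | (6S,7S,8S,10R)-C8 TBS ether | COc1ccc(COC[C@](C)(O[Si](CC)(CC)CC)C[C@H](O[Si](C)(C)C(C)(C)C)[C@H]2CC(=O)O[C@@H]2CO[Si](CC)(CC)CC)cc1 | intermediate
14 | (6S,7S,8S,10R)-C5 aldehyde (formyl group on C6 of the lactone) | COc1ccc(COC[C@](C)(O[Si](CC)(CC)CC)C[C@H](O[Si](C)(C)C(C)(C)C)[C@H]2CC(=O)O[C@@H]2C=O)cc1 | intermediate
15 | (4Z,6S,7S,8S,10R)-C4 vinyl iodide (C6–CH=C(I)CH3, iodine cis to C6) | COc1ccc(COC[C@](C)(O[Si](CC)(CC)CC)C[C@H](O[Si](C)(C)C(C)(C)C)[C@H]2CC(=O)O[C@@H]2/C=C(/C)I)cc1 | intermediate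
16 | vinylboronic acid pinacol ester (4,4,5,5-tetramethyl-2-vinyl-1,3,2-dioxaborolane) | C=CB1OC(C)(C)C(C)(C)O1 | starting material
17 | (4Z,6R,7S,8S,10R)-diene PMB ether (C6–CH=C(CH3)–CH=CH2, vinyl cis to C6) | COc1ccc(COC[C@](C)(O[Si](CC)(CC)CC)C[C@H](O[Si](C)(C)C(C)(C)C)[C@H]2CC(=O)O[C@@H]2/C=C(/C)C=C)cc1 | intermediate
18 | (4Z,6R,7S,8S,10R)-diene C1 alcohol | OC[C@](C)(O[Si](CC)(CC)CC)C[C@H](O[Si](C)(C)C(C)(C)C)[C@H]1CC(=O)O[C@@H]1/C=C(/C)C=C | intermediate
19 | (4Z,6R,7S,8S,10R)-diene C1 aldehyde | O=C[C@](C)(O[Si](CC)(CC)CC)C[C@H](O[Si](C)(C)C(C)(C)C)[C@H]1CC(=O)O[C@@H]1/C=C(/C)C=C | intermediate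
20 | (4Z,6R,7S,8S,10R)-seco diene (E)-aldoxime | O/N=C/[C@](C)(O[Si](CC)(CC)CC)C[C@H](O[Si](C)(C)C(C)(C)C)[C@H]1CC(=O)O[C@@H]1/C=C(/C)C=C | intermediate
21 | C1 hydroximoyl chloride of 20 | ON=C(Cl)[C@](C)(O[Si](CC)(CC)CC)C[C@H](O[Si](C)(C)C(C)(C)C)[C@H]1CC(=O)O[C@@H]1/C=C(/C)C=C | intermediate (not isolated)
22 | C1 nitrile oxide | [O-][N+]#C[C@](C)(O[Si](CC)(CC)CC)C[C@H](O[Si](C)(C)C(C)(C)C)[C@H]1CC(=O)O[C@@H]1/C=C(/C)C=C | intermediate (not isolated)
23 | (3S,6R,7S,8S,10R)-isoxazoline-bridged ten-membered carbocycle (C1=N, O on C3; 3S drawn) | C1C(=O)O[C@@H]2/C=C(/C)[C@@H]3CC(=NO3)[C@](C)(O[Si](CC)(CC)CC)C[C@H](O[Si](C)(C)C(C)(C)C)[C@@H]12 | intermediate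
24 | β-hydroxy imine (C1=NH, C3–OH) | C1C(=O)O[C@@H]2/C=C(/C)[C@@H](O)CC(=N)[C@](C)(O[Si](CC)(CC)CC)C[C@H](O[Si](C)(C)C(C)(C)C)[C@@H]12 | intermediate (not isolated)
25 | (3S,6R,7S,8S,10R)-3-hydroxy-1-ketone | C1C(=O)O[C@@H]2/C=C(/C)[C@@H](O)CC(=O)[C@](C)(O[Si](CC)(CC)CC)C[C@H](O[Si](C)(C)C(C)(C)C)[C@@H]12 | intermediate
26 | (6R,7S,8S,10R)-1,3-diketone | C1C(=O)O[C@@H]2/C=C(/C)C(=O)CC(=O)[C@](C)(O[Si](CC)(CC)CC)C[C@H](O[Si](C)(C)C(C)(C)C)[C@@H]12 | intermediate
27 | 10-hydroxy-1,3-diketone | C1C(=O)O[C@@H]2/C=C(/C)C(=O)CC(=O)[C@](C)(O)C[C@H](O[Si](C)(C)C(C)(C)C)[C@@H]12 | intermediate (not isolated)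
28 | (6R,7S,8S,10R)-13-nor furanone lactone 8-O-TBS ether | C1C(=O)O[C@@H]2/C=C(/C)C3=CC(=O)[C@@](C)(C[C@H](O[Si](C)(C)C(C)(C)C)[C@@H]12)O3 | intermediate
29 | Mannich base, 11-(dimethylaminomethyl) derivative of 28 (C11 epimers) | CN(C)CC1C(=O)O[C@@H]2/C=C(/C)C3=CC(=O)[C@@](C)(C[C@H](O[Si](C)(C)C(C)(C)C)[C@@H]12)O3 | intermediate (not isolated)
30 | trimethylammonium iodide of 29 | C[N+](C)(C)CC1C(=O)O[C@@H]2/C=C(/C)C3=CC(=O)[C@@](C)(C[C@H](O[Si](C)(C)C(C)(C)C)[C@@H]12)O3.[I-] | intermediate (not isolated)
31 | (6R,7S,8S,10R)-8-O-TBS-8-deangeloyl-lychnopholide | C=C1C(=O)O[C@@H]2/C=C(/C)C3=CC(=O)[C@@](C)(C[C@H](O[Si](C)(C)C(C)(C)C)[C@@H]12)O3 | intermediate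
32 | (6R,7R,8S,10R)-8-deangeloyl-lychnopholide (C8 alcohol) | C=C1C(=O)O[C@@H]2/C=C(/C)C3=CC(=O)[C@@](C)(C[C@H](O)[C@@H]12)O3 | intermediate
33 | angelic acid [(Z)-2-methylbut-2-enoic acid] | C/C=C(/C)C(=O)O | starting material
34 | angelic 2,4,6-trichlorobenzoic anhydride | C/C=C(/C)C(=O)OC(=O)c1c(Cl)cc(Cl)cc1Cl | intermediate (not isolated)
35 | lychnopholide (6R,7R,8S,10R) | C=C1C(=O)O[C@@H]2/C=C(/C)C3=CC(=O)[C@@](C)(C[C@H](OC(=O)/C(C)=C\C)[C@@H]12)O3 | target

## Step count and least certain steps

Total step count: 21. Longest linear sequence: 20 steps (steps 1–3 and 5–21, from 1 to 35); the butenolide branch contributes step 4.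

**Step 15 (key step).** The most likely failure is that ring closure is too slow against furoxan dimerisation or oligomerisation of 22, because the transition state must build a strained ten-membered ring; closure in the fused sense (C1 to C3) is a lesser risk. The fallback leaves the dipolar route and closes the same C1–C2 bond by an aldol addition.
- Setting out from vinyl iodide 15, Stille coupling with tributyl(1-ethoxyvinyl)stannane (Pd(PPh3)4, then dilute acid) gives the Z-enone methyl ketone F1.
- DDQ and Dess–Martin oxidation, as in steps 12 and 13, give alcohol F2 and keto aldehyde F3.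
- A boron aldol under high dilution (Bu2BOTf, i-Pr2NEt) enolises only the methyl ketone and closes the ring to the macrocyclic β-hydroxy ketone F4.
- Dess–Martin oxidation of F4 gives diketone 26, where the route is rejoined.

**Step 7.** Facial selectivity may be poor or reversed, because the catalyst works against the Felkin–Anh bias of C7 and the C9 flank is not small. The fallback uses the substrate bias and then inverts.
- From ketone 11, LiBH(s-Bu)3 at −78 °C gives the Felkin product, the 8R alcohol F5.
- Mitsunobu reaction with chloroacetic acid (PPh3, diisopropyl azodicarboxylate) inverts C8 and gives the 8S chloroacetate F6.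
- Thiourea with NaHCO3 in ethanol removes the chloroacetyl group and returns alcohol 12.

**Step 10.** The Z/E ratio may erode, or the α-oxygenated aldehyde may be lost through epimerisation at C6 or decomposition under the basic ylide. The fallback builds the same alkene by two cross-couplings.
- From aldehyde 14, Corey–Fuchs olefination (CBr4, PPh3) gives the 1,1-dibromoalkene F7.
- A trans-selective Negishi methylation (MeZnCl, Pd(t-Bu3P)2) replaces the bromine trans to C6 and gives the (Z)-bromoalkene F8.
- Suzuki–Miyaura coupling of F8 with 16, as in step 11, gives diene 17.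

**Step 16.** The allylic C3 hydroxyl of 25 may be lost by β-elimination to a cross-conjugated dienone, or the ring may open by retro-aldol cleavage in the hot medium. The fallback never forms the aldol.
- From cycloadduct 23, dehydrogenation with activated MnO2 in refluxing benzene gives isoxazole F9.
- Mo(CO)6 in MeCN/H2O opens F9 to enaminone F10, in which C3 is already a carbonyl.
- Mild aqueous acid (oxalic acid) hydrolyses the enamine and gives diketone 26.

**Step 19.** Proton transfer to the lactone enolate from the vinylogous C6 hydrogen of the furanone dienone, or direct deprotonation there, may scramble C6 or degrade the furanone. The fallback does the enolate chemistry before the furanone exists and carries the amine as a masked methylene.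
- From cycloadduct 23, LiN(SiMe3)2 and CH2=NMe2+ I− give the amino isoxazoline F11.
- The conditions of steps 16 and 17 give the amino β-hydroxy ketone F12 and the amino diketone F13; ammonia set free in the first of these finds no Michael acceptor.
- The conditions of step 18 give Mannich base 29, which is quaternised and eliminated as in step 19 to give 31.

## Further compounds

F1 | step 15 | Z-enone methyl ketone (C3 acetyl on C4; PMB ether) | COc1ccc(COC[C@](C)(O[Si](CC)(CC)CC)C[C@H](O[Si](C)(C)C(C)(C)C)[C@H]2CC(=O)O[C@@H]2/C=C(/C)C(C)=O)cc1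
F2 | step 15 | methyl ketone C1 alcohol | OC[C@](C)(O[Si](CC)(CC)CC)C[C@H](O[Si](C)(C)C(C)(C)C)[C@H]1CC(=O)O[C@@H]1/C=C(/C)C(C)=O
F3 | step 15 | keto aldehyde (C1 aldehyde, C3 methyl ketone) | O=C[C@](C)(O[Si](CC)(CC)CC)C[C@H](O[Si](C)(C)C(C)(C)C)[C@H]1CC(=O)O[C@@H]1/C=C(/C)C(C)=O
F4 | step 15 | macrocyclic β-hydroxy ketone (C1–OH, C3=O; C1 epimers) | C1C(=O)O[C@@H]2/C=C(/C)C(=O)CC(O)[C@](C)(O[Si](CC)(CC)CC)C[C@H](O[Si](C)(C)C(C)(C)C)[C@@H]12
F5 | step 7 | 8R alcohol (C8 epimer of 12) | COc1ccc(COC[C@](C)(O[Si](CC)(CC)CC)C[C@@H](O)[C@H]2CC(=O)O[C@@H]2CO[Si](CC)(CC)CC)cc1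
F6 | step 7 | 8S chloroacetate | COc1ccc(COC[C@](C)(O[Si](CC)(CC)CC)C[C@H](OC(=O)CCl)[C@H]2CC(=O)O[C@@H]2CO[Si](CC)(CC)CC)cc1
F7 | step 10 | 1,1-dibromoalkene (C6–CH=CBr2) | COc1ccc(COC[C@](C)(O[Si](CC)(CC)CC)C[C@H](O[Si](C)(C)C(C)(C)C)[C@H]2CC(=O)O[C@@H]2C=C(Br)Br)cc1
F8 | step 10 | (Z)-bromoalkene (C6–CH=C(Br)CH3, bromine cis to C6) | COc1ccc(COC[C@](C)(O[Si](CC)(CC)CC)C[C@H](O[Si](C)(C)C(C)(C)C)[C@H]2CC(=O)O[C@@H]2/C=C(/C)Br)cc1
F9 | step 16 | isoxazole-bridged carbocycle | C1C(=O)O[C@@H]2/C=C(/C)c3cc(no3)[C@](C)(O[Si](CC)(CC)CC)C[C@H](O[Si](C)(C)C(C)(C)C)[C@@H]12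
F10 | step 16 | enaminone (C3=O, C1–NH2, C1=C2) | C1C(=O)O[C@@H]2/C=C(/C)C(=O)C=C(N)[C@](C)(O[Si](CC)(CC)CC)C[C@H](O[Si](C)(C)C(C)(C)C)[C@@H]12
F11 | step 19 | amino isoxazoline (11-dimethylaminomethyl derivative of 23) | CN(C)CC1C(=O)O[C@@H]2/C=C(/C)[C@@H]3CC(=NO3)[C@](C)(O[Si](CC)(CC)CC)C[C@H](O[Si](C)(C)C(C)(C)C)[C@@H]12
F12 | step 19 | amino β-hydroxy ketone | CN(C)CC1C(=O)O[C@@H]2/C=C(/C)[C@@H](O)CC(=O)[C@](C)(O[Si](CC)(CC)CC)C[C@H](O[Si](C)(C)C(C)(C)C)[C@@H]12
F13 | step 19 | amino 1,3-diketone | CN(C)CC1C(=O)O[C@@H]2/C=C(/C)C(=O)CC(=O)[C@](C)(O[Si](CC)(CC)CC)C[C@H](O[Si](C)(C)C(C)(C)C)[C@@H]12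
A1 | alternative 1 | 3-oxo heliangolide (1(10)E,4Z-dien-3-one 6,12-olide 8-angelate) | C=C1C(=O)O[C@@H]2/C=C(/C)C(=O)C/C=C(C)/C[C@H](OC(=O)/C(C)=C\C)[C@@H]12
A2 | alternative 1 | 1-hydroxy bridged enol ether (1-dihydrolychnopholide) | C=C1C(=O)O[C@@H]2/C=C(/C)C3=C[C@H](O)[C@@](C)(C[C@H](OC(=O)/C(C)=C\C)[C@@H]12)O3
A3 | alternative 2 | seco Z-iodoalkene C6 aldehyde with furanone, angelate and C12 silyl ether | O=C[C@H](C(=C)CO[Si](C)(C)C(C)(C)C)[C@@H](OC(=O)/C(C)=C\C)C[C@@]1(C)OC(/C(C)=C\I)=CC1=O
A4 | alternative 2 | bridged C6 allylic alcohol with C12 silyl ether | O[C@@H]1/C=C(/C)C2=CC(=O)[C@@](C)(C[C@H](OC(=O)/C(C)=C\C)[C@H]1C(=C)CO[Si](C)(C)C(C)(C)C)O2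
A5 | alternative 3 | seco 3-unsubstituted furanone with Z-vinyl iodide at C4 | O=C1C=CO[C@]1(C)C[C@H](O[Si](C)(C)C(C)(C)C)[C@H]2CC(=O)O[C@@H]2/C=C(/C)I
A6 | alternative 3 | bridged tricycle lacking the C13 methylene, C8 silyl ether (same as 28) | C1C(=O)O[C@@H]2/C=C(/C)C3=CC(=O)[C@@](C)(C[C@H](O[Si](C)(C)C(C)(C)C)[C@@H]12)O3
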